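Ring B, the ten-membered carbocycle C1–C10 that carries methyl groups on C4 and C10 and the lactone oxygen on C6, is a eudesmane decalin whose shared C5–C10 bond has been cut, and the route rests on making that cut with light. A trans-fused eudesma-1,3,7(11)-trien-12,6-olide bearing 8α-OTBS and 13-OAc, prepared from artemisin, is irradiated; conrotatory 6π opening of its C1=C2–C3=C4 diene breaks C5–C10 and in one operation delivers ring B with E alkenes at C1=C10 and C4=C5 and a Z alkene at C2=C3. Diimide reduction, double epoxidation and a base-triggered eliminative ether closure then supply ring A, the C10 carbinol and the C5=C6 ylidene.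

Key step: step 9

Assumption: artemisin (8α-hydroxy-α-santonin, CAS 481-05-0) is bought from natural-product suppliers; it brings all fifteen carbons, the trans-lactone and the equatorial 8α oxygen, which allylic oxidation of a C7=C11 butenolide would not place reliably (axial 8β delivery or attack at C6–H is expected).

Numbering: eudesmane/germacrane numbering throughout (C1–C10 ring carbons, C11–C13 lactone carbons, C14 on C10, C15 on C4); α/β refer to the usual eudesmane drawing with the C10 methyl β.

Design notes:
- C13 is oxygenated through the exocyclic C11=C13 alkene, because radical bromination of the butenolide would go to C6.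
- Ring A is saturated by hydrogenation, because dissolving metals would cleave the C6–O bond (vinylogously α to the C3 ketone).
- The diene is made last and under neutral conditions, because the butenolide with its C6 proton and allylic acetate does not tolerate strong base.

Step 1
Reactants: 1 artemisin
Product: 2 8-O-TBS-artemisin
Conditions: TBSCl, imidazole, DMAP (cat.), DMF, 40 °C
Reagents that add atoms: tert-butyldimethylsilyl chloride, CC(C)(C)[Si](C)(C)Cl
Why: Silyl ether formation at the only hydroxyl group (secondary, equatorial 8α) should mask it for the enolate chemistry that follows; no stereocentre is touched.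

Step 2
Reactants: 2 8-O-TBS-artemisin
Product: 4 trans-fused tetrahydro ketone with equatorial 4α-methyl, via 4β-methyl epimer 3 (not isolated)
Conditions: H2 (1 atm), 10% Pd/C, EtOAc, 23 °C; filter; DBU (0.2 equiv), toluene, 40 °C
Reagents that add atoms: none
Why: Heterogeneous catalytic hydrogenation should saturate C1=C2 and C4=C5 from the α face, away from the axial C10 methyl, which sets 5α-H (trans ring fusion) and first an axial 4β-methyl; epimerisation through the C3 enolate then relieves the syn-axial C14/C15 contact and gives the equatorial 4α-methyl ketone.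

Step 3
Reactants: 4 trans-fused tetrahydro ketone
Product: 7 ring A enone with α-methylene lactone, via bis-selenide 5 (not isolated), via bis-selenoxide 6 (not isolated)
Conditions: LiN(iPr)2 (2.3 equiv), THF, −78 °C; PhSeCl (2.4 equiv), −78 °C; then pyridine, 30% H2O2, CH2Cl2, 0 → 23 °C
Reagents that add atoms: none
Why: Double α-selenenylation of the kinetic C2 ketone enolate and the C11 lactone enolate followed by selenoxide syn-elimination should give the C1=C2 enone and, because selenium enters C11 on the β face anti to H7 so that only the C13 hydrogens are syn to it, the exocyclic C11=C13 alkene; C11 ceases to be a stereocentre.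

Step 4
Reactants: 7 ring A enone with α-methylene lactone
Product: 8 11β,13-diol
Conditions: OsO4 (2 mol%), NMO (1.1 equiv), citric acid (0.5 equiv), t-BuOH/H2O, 23 °C
Reagents that add atoms: osmium tetroxide, O=[Os](=O)(=O)=O; N-methylmorpholine N-oxide, C[N+]1([O-])CCOCC1; water, O
Why: Upjohn-type syn-dihydroxylation should pick the unhindered 1,1-disubstituted C11=C13 alkene over the ring A enone, whose β-carbon C1 is neopentylic; attack anti to H7α is expected to place the tertiary hydroxyl on the β face of C11, a centre that is erased again in step 6.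

Step 5
Reactants: 8 11β,13-diol
Product: 9 13-monoacetate
Conditions: Ac2O (1.2 equiv), pyridine, CH2Cl2, 0 °C
Reagents that add atoms: acetic anhydride, CC(=O)OC(C)=O
Why: Acylation should be selective for the primary C13 hydroxyl, the tertiary α-hydroxy lactone being far less reactive; no stereocentre changes.

Step 6
Reactants: 9 13-monoacetate
Product: 11 13-acetoxy butenolide enone, via chlorosulfite 10 (not isolated)
Conditions: SOCl2, pyridine, CH2Cl2, −20 → 0 °C
Reagents that add atoms: none
Why: Anti E2 dehydration of the tertiary alcohol through its chlorosulfite should remove H7α, which is antiperiplanar to the 11β leaving group, and give the tetrasubstituted conjugated C7=C11 alkene rather than an enol acetate toward C13 (the syn-selective Burgess reagent would reach the same alkene from the C11 epimer); C7 and C11 become trigonal.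

Step 7
Reactants: 11 13-acetoxy butenolide enone
Product: 12 3β-allylic alcohol
Conditions: NaBH4, CeCl3·7H2O, MeOH, −78 °C
Reagents that add atoms: none
Why: Luche 1,2-reduction should touch only the enone carbonyl (the tetrasubstituted butenolide and the acetate are inert at −78 °C), hydride arriving axially from the α face to give the pseudo-equatorial 3β alcohol, a centre that is removed in step 8.

Step 8
Reactants: 12 3β-allylic alcohol
Product: 14 trans-fused eudesma-1,3,7(11)-trienolide (key-step precursor), via alkoxysulfurane 13 (not isolated)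
Conditions: Martin sulfurane Ph2S[OC(CF3)2Ph]2 (1.5 equiv), CH2Cl2, 0 → 23 °C, argon, dark
Reagents that add atoms: none
Why: Neutral dehydration of the allylic alcohol with Martin sulfurane should give the 1,3-diene, because the activated allylic C3–O bond can only eliminate toward H4 (C2 is vinylic, C10 is quaternary), so C1=C2–C3=C4 forms while C5 and C10, and hence the trans fusion, stay untouched.

Step 9
Reactants: 14 trans-fused eudesma-1,3,7(11)-trienolide
Product: 15 (1(10)E,2Z,4E)-germacratetraenolide
Conditions: hν (254 nm, low-pressure Hg lamp, quartz well), degassed Et2O (2 mM), −78 °C; stop near the photostationary composition; solution kept below −60 °C and used at once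
Reagents that add atoms: none
Why: Excitation of the homoannular C1=C2–C3=C4 diene (absorbing near 265 nm, far above the butenolide near 220 nm) triggers a conrotatory 6π electrocyclic ring opening that breaks the C5–C10 σ bond, the same reaction type as the provitamin D to previtamin D opening and the known opening of trans-fused eudesma-1,3-dienes to cyclodecatrienes. Ring B, the ten-membered carbocycle, is not closed by a cyclisation but unveiled by ring expansion when the bond shared by the two six-membered rings is cleaved. No stereocentre is created; C5 and C10 become trigonal and C6 and C8 are untouched. Because the ring fusion is trans, conrotation swings C6 and C9 outward together, so C4=C5 and C1=C10 are both E while the ring-locked C2=C3 stays Z. The step needs chromophore selectivity and freedom from secondary reactions: the diene takes nearly all of the 254 nm light, oxygen is excluded, irradiation is stopped near the photostationary point, and −78 °C suppresses thermal disrotatory reclosure and Cope rearrangement of the triene.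

Step 10
Reactants: 15 (1(10)E,2Z,4E)-germacratetraenolide
Product: 16 (1(10)E,4E)-germacra-1(10),4,7(11)-trienolide
Conditions: MeOH added to the cold photolysate; KO2CN=NCO2K (10 equiv), AcOH (20 equiv, slow addition), −40 → −15 °C
Reagents that add atoms: none
Why: Diimide reduction transfers H2 in a concerted syn fashion and discriminates strongly by substitution, so the cis-disubstituted C2=C3 alkene should be reduced ahead of the trisubstituted C1=C10 and C4=C5 and the tetrasubstituted butenolide alkene, without hydrogenolysis of the allylic C–O bonds and without forming a stereocentre.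

Step 11
Reactants: 16 (1(10)E,4E)-germacra-1(10),4,7(11)-trienolide
Product: 18 (1R,10R,4R,5R)-bis-epoxide, via 1,10-epoxide 17 (not isolated)
Conditions: mCPBA (2.4 equiv), NaHCO3, CH2Cl2, 0 °C
Reagents that add atoms: meta-chloroperbenzoic acid, OOC(=O)c1cccc(Cl)c1
Why: Prilezhaev epoxidation should oxidise the two electron-rich trisubstituted E alkenes (C1=C10 first, the butenolide alkene not at all); in the costunolide-type conformer with C14 and C15 syn the peracid reaches each alkene only from its outer face, which sets C1, C10, C4 and C5 all R.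

Step 12
Reactants: 18 (1R,10R,4R,5R)-bis-epoxide
Product: 20 1,4-epoxy-10-hydroxy-5-ylidene butenolide (8-OTBS), via hydroxy epoxide 19 (not isolated)
Conditions: DBU (1.2 equiv), CH2Cl2, 0 → 23 °C
Reagents that add atoms: none
Why: DBU should remove the γ-proton H6 of the butenolide, the furanolate then opens the adjacent C4–C5 epoxide by vinylogous E1cB elimination to give the C5=C6 ylidene (C4 cis to C7, the only geometry the ring allows) and the C4 alkoxide, and this attacks the C1–C10 epoxide at C1 from inside the ring in a 5-exo-tet opening with inversion, so that C1 becomes S, C10 keeps its oxygen as the tertiary alcohol (R) and C4 stays R.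

Step 13
Reactants: 20 1,4-epoxy-10-hydroxy-5-ylidene butenolide (8-OTBS)
Product: 21 C8 alcohol
Conditions: HF·pyridine, pyridine, THF, 0 → 23 °C
Reagents that add atoms: none
Why: Fluoride-mediated desilylation under buffered acidic conditions should leave the acetate, the enol lactone and the tertiary alcohol untouched; no stereocentre is affected.

Step 14
Reactants: 21 C8 alcohol; 22 methacrylic anhydride
Product: 23 CNP0516045.1
Conditions: DMAP (0.2 equiv), Et3N, CH2Cl2, 0 °C
Reagents that add atoms: methacrylic anhydride, C=C(C)C(=O)OC(=O)C(C)=C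
Why: DMAP-catalysed acyl transfer (Steglich-type) should esterify the secondary C8 alcohol while the tertiary C10 alcohol does not react; the C8 configuration (S, carried from artemisin) is retained.

Compound list

1 | artemisin (8α-hydroxy-3-oxoeudesma-1,4-dien-12,6α-olide; 6βH, 7αH, 11βH, 10β-methyl) | C[C@H]1[C@@H]2[C@@H](O)C[C@]3(C=CC(=O)C(=C3[C@H]2OC1=O)C)C | starting material
2 | 8-O-TBS-artemisin (8α-tert-butyldimethylsilyloxy derivative of 1) | C[C@H]1[C@@H]2[C@@H](O[Si](C)(C)C(C)(C)C)C[C@]3(C=CC(=O)C(=C3[C@H]2OC1=O)C)C | intermediate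
3 | 8α-TBSO-3-oxo-4β-methyl-5αH-eudesman-12,6α-olide (kinetic C4 epimer, axial methyl; not isolated) | C[C@H]1[C@@H]2[C@@H](O[Si](C)(C)C(C)(C)C)C[C@@]3(C)CCC(=O)[C@H](C)[C@@H]3[C@H]2OC1=O | intermediate
4 | 8α-TBSO-3-oxo-4α-methyl-5αH-eudesman-12,6α-olide (trans-decalin, equatorial C4 methyl, 11βH) | C[C@H]1[C@@H]2[C@@H](O[Si](C)(C)C(C)(C)C)C[C@@]3(C)CCC(=O)[C@@H](C)[C@@H]3[C@H]2OC1=O | intermediate
5 | 2α,11β-bis(phenylselanyl) derivative of 4 (C13 methyl on the α face of C11; not isolated) | C[C@@]1([Se]c4ccccc4)[C@@H]2[C@@H](O[Si](C)(C)C(C)(C)C)C[C@@]3(C)C[C@@H]([Se]c5ccccc5)C(=O)[C@@H](C)[C@@H]3[C@H]2OC1=O | intermediate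
6 | bis-selenoxide of 5 (mixture at selenium; not isolated) | C[C@@]1([Se](=O)c4ccccc4)[C@@H]2[C@@H](O[Si](C)(C)C(C)(C)C)C[C@@]3(C)C[C@@H]([Se](=O)c5ccccc5)C(=O)[C@@H](C)[C@@H]3[C@H]2OC1=O | intermediate
7 | 8α-TBSO-3-oxo-4α-methyl-5αH-eudesma-1,11(13)-dien-12,6α-olide | C=C1[C@@H]2[C@@H](O[Si](C)(C)C(C)(C)C)C[C@@]3(C)C=CC(=O)[C@@H](C)[C@@H]3[C@H]2OC1=O | intermediate
8 | 8α-TBSO-11β,13-dihydroxy-3-oxo-4α-methyl-5αH-eudesm-1-en-12,6α-olide | OC[C@@]1(O)[C@@H]2[C@@H](O[Si](C)(C)C(C)(C)C)C[C@@]3(C)C=CC(=O)[C@@H](C)[C@@H]3[C@H]2OC1=O | intermediate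
9 | 13-acetate of 8 (11β-hydroxyl free) | CC(=O)OC[C@@]1(O)[C@@H]2[C@@H](O[Si](C)(C)C(C)(C)C)C[C@@]3(C)C=CC(=O)[C@@H](C)[C@@H]3[C@H]2OC1=O | intermediate
10 | 11β-chlorosulfite of 9 (not isolated) | CC(=O)OC[C@@]1(OS(=O)Cl)[C@@H]2[C@@H](O[Si](C)(C)C(C)(C)C)C[C@@]3(C)C=CC(=O)[C@@H](C)[C@@H]3[C@H]2OC1=O | intermediate
11 | 13-acetoxy-8α-TBSO-3-oxo-4α-methyl-5αH-eudesma-1,7(11)-dien-12,6α-olide | CC(C)(C)[Si](C)(C)O[C@H]1C[C@@]2(C)C=CC(=O)[C@@H](C)[C@@H]2[C@H]3OC(=O)C(COC(C)=O)=C31 | intermediate
12 | 13-acetoxy-8α-TBSO-3β-hydroxy-4α-methyl-5αH-eudesma-1,7(11)-dien-12,6α-olide | CC(C)(C)[Si](C)(C)O[C@H]1C[C@@]2(C)C=C[C@H](O)[C@@H](C)[C@@H]2[C@H]3OC(=O)C(COC(C)=O)=C31 | intermediate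
13 | 3β-O-alkoxysulfurane of 12, Ph2S(OR)[OC(CF3)2Ph] (not isolated) | CC(C)(C)[Si](C)(C)O[C@H]1C[C@@]2(C)C=C[C@H](OS(c4ccccc4)(c5ccccc5)OC(c6ccccc6)(C(F)(F)F)C(F)(F)F)[C@@H](C)[C@@H]2[C@H]3OC(=O)C(COC(C)=O)=C31 | intermediate
14 | 13-acetoxy-8α-TBSO-5αH-eudesma-1,3,7(11)-trien-12,6α-olide (trans-fused, 10β-methyl, 6βH; key-step precursor) | CC(C)(C)[Si](C)(C)O[C@H]1C[C@@]2(C)C=CC=C(C)[C@@H]2[C@H]3OC(=O)C(COC(C)=O)=C31 | intermediate
15 | (1(10)E,2Z,4E)-13-acetoxy-8-TBSO-germacra-1(10),2,4,7(11)-tetraen-12,6-olide (C6 and C8 as in 14; key-step product) | CC(C)(C)[Si](C)(C)O[C@H]1C/C(C)=C/C=C\C(C)=C\[C@H]3OC(=O)C(COC(C)=O)=C31 | intermediate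
16 | (1(10)E,4E)-13-acetoxy-8-TBSO-germacra-1(10),4,7(11)-trien-12,6-olide (C6 and C8 as in 14) | CC(C)(C)[Si](C)(C)O[C@H]1C/C(C)=C/CC/C(C)=C/[C@H]3OC(=O)C(COC(C)=O)=C31 | intermediate
17 | (1R,10R)-1,10-epoxide of 16 (not isolated) | CC(C)(C)[Si](C)(C)O[C@H]1C[C@@]4(C)O[C@@H]4CC/C(C)=C/[C@H]3OC(=O)C(COC(C)=O)=C31 | intermediate
18 | (1R,10R,4R,5R)-1,10:4,5-bis-epoxide of 16 | CC(C)(C)[Si](C)(C)O[C@H]1C[C@@]4(C)O[C@@H]4CC[C@@]5(C)O[C@@H]5[C@H]3OC(=O)C(COC(C)=O)=C31 | intermediate
19 | (1R,10R)-1,10-epoxy-(4R)-4-hydroxy-(5E)-13-acetoxy-8-TBSO-germacra-5,7(11)-dien-12,6-olide (not isolated) | CC(C)(C)[Si](C)(C)O[C@H]1C[C@@]4(C)O[C@@H]4CC[C@@](C)(O)/C=C3/OC(=O)C(COC(C)=O)=C31 | intermediate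
20 | (1S,4R,5E,8S,10R)-13-acetoxy-1,4-epoxy-10-hydroxy-8-TBSO-germacra-5,7(11)-dien-12,6-olide | CC(C)(C)[Si](C)(C)O[C@H]1C[C@@](C)(O)[C@@H]2CC[C@](C)(/C=C3/OC(=O)C(COC(C)=O)=C31)O2 | intermediate
21 | (1S,4R,5E,8S,10R)-13-acetoxy-1,4-epoxy-8,10-dihydroxygermacra-5,7(11)-dien-12,6-olide | O[C@H]1C[C@@](C)(O)[C@@H]2CC[C@](C)(/C=C3/OC(=O)C(COC(C)=O)=C31)O2 | intermediate
22 | methacrylic anhydride | C=C(C)C(=O)OC(=O)C(C)=C | starting material
23 | CNP0516045.1 (8-O-methacrylate of 21) | C=C(C)C(=O)O[C@H]1C[C@@](C)(O)[C@@H]2CC[C@](C)(/C=C3/OC(=O)C(COC(C)=O)=C31)O2 | target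

Total step count: 14. Longest linear sequence: 14 steps (1 → 23); methacrylic anhydride 22 is used as bought.

Steps most likely to fail, in this order: step 9, step 12, step 11.

Step 9. What may go wrong: light is shared with, or energy is passed to, the butenolide; the triene is consumed by secondary photoreactions (E/Z isomerisation, bicyclisation) before the diene is used up; or the triene recloses thermally during handling. Fallback: open the ring before the lactone becomes a chromophore. Setting out from hydroxy lactone 9, Luche reduction (NaBH4, CeCl3·7H2O, MeOH, −78 °C) should give the 3β-allylic alcohol F1. Acid-catalysed dehydration (PPTS, benzene, 60 °C; the tertiary α-hydroxy lactone cannot ionise) should give the 1,3-diene F2. Irradiation at 254 nm in Et2O at −78 °C should give the saturated-lactone triene F3, whose only chromophore is the diene. Diimide (KO2CN=NCO2K, AcOH, −40 °C) should give the germacra-1(10),4-diene F4. SOCl2/pyridine, through the chlorosulfite F5, should then install the C7=C11 alkene, which rejoins the route at 16.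

Step 12. What may go wrong: the furanolate expels the C13 acetate (E1cB toward C13) faster than it opens the C4–C5 epoxide, or prolonged base exposure strips the acetate from the product after γ-deprotonation at C8. Fallback: take the acetate off under neutral conditions and put it back after the cascade. Setting out from 18, enzymatic hydrolysis (Candida antarctica lipase B, pH 7 phosphate buffer/MTBE, 30 °C) should give the 13-hydroxy bis-epoxide F6. DBU in CH2Cl2 then runs the same elimination and 5-exo closure without a leaving group on C13 and should give the 13-hydroxy ether F7. Selective acetylation of the primary alcohol (Ac2O, pyridine, 0 °C; the tertiary C10 alcohol is inert) returns to the route at 20.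

Step 11. What may go wrong: acid-promoted transannular cyclisation of mono-epoxide 17 onto C4=C5, or poor facial selectivity if a second ring conformer exposes the inner face of either alkene. Fallback: replace substrate control by catalyst control under non-acidic conditions. Shi epoxidation of 16 (D-fructose-derived ketone, KHSO5, K2CO3 buffer, MeCN/dimethoxymethane/H2O, 0 °C) has an intrinsic (R,R) preference for E-trisubstituted alkenes that matches all four centres. It sets out from 16 and returns at 18 without a new intermediate.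

Further compounds

F1 | step 9 | 13-acetoxy-8α-TBSO-3β,11β-dihydroxy-4α-methyl-5αH-eudesm-1-en-12,6α-olide | CC(=O)OC[C@@]1(O)[C@@H]2[C@@H](O[Si](C)(C)C(C)(C)C)C[C@@]3(C)C=C[C@H](O)[C@@H](C)[C@@H]3[C@H]2OC1=O
F2 | step 9 | 13-acetoxy-8α-TBSO-11β-hydroxy-5αH-eudesma-1,3-dien-12,6α-olide | CC(=O)OC[C@@]1(O)[C@@H]2[C@@H](O[Si](C)(C)C(C)(C)C)C[C@@]3(C)C=CC=C(C)[C@@H]3[C@H]2OC1=O
F3 | step 9 | (1(10)E,2Z,4E)-13-acetoxy-8-TBSO-11-hydroxygermacra-1(10),2,4-trien-12,6-olide | CC(=O)OC[C@@]1(O)[C@@H]2[C@@H](O[Si](C)(C)C(C)(C)C)C/C(C)=C/C=C\C(C)=C\[C@H]2OC1=O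
F4 | step 9 | (1(10)E,4E)-13-acetoxy-8-TBSO-11-hydroxygermacra-1(10),4-dien-12,6-olide | CC(=O)OC[C@@]1(O)[C@@H]2[C@@H](O[Si](C)(C)C(C)(C)C)C/C(C)=C/CC/C(C)=C/[C@H]2OC1=O
F5 | step 9 | 11-chlorosulfite of F4 | CC(=O)OC[C@@]1(OS(=O)Cl)[C@@H]2[C@@H](O[Si](C)(C)C(C)(C)C)C/C(C)=C/CC/C(C)=C/[C@H]2OC1=O
F6 | step 12 | 13-hydroxy analogue of bis-epoxide 18 | CC(C)(C)[Si](C)(C)O[C@H]1C[C@@]4(C)O[C@@H]4CC[C@@]5(C)O[C@@H]5[C@H]3OC(=O)C(CO)=C31
F7 | step 12 | 13-hydroxy analogue of 20 | CC(C)(C)[Si](C)(C)O[C@H]1C[C@@](C)(O)[C@@H]2CC[C@](C)(/C=C3/OC(=O)C(CO)=C31)O2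
F0 | step 11 | none | none
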